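**The leftover.** After 90.0 s the ochre run reads 58.6% ring, so 41.4% of the starting material charged stands as something else. The last two readings differ by 0.1 percentage points, inside the scatter of 1 point.

| setting | ochre | Friday's | Wednesday's | Monday's | Tuesday's | Sunday's |
|---|---|---|---|---|---|---|
| starting material | 0.55 M | 0.12 M | 1.5 M | 0.50 M | 0.50 M | 0.80 M |
| activator | 1.1 equiv | 1.10 equiv | 1.10 equiv | 1.10 equiv | 4.40 equiv | 1.70 equiv |
| remark | run made earlier |  |  |  |  |  |
| time |  | 8.0 min | 8.0 min | 8.0 min | 8.0 min | 8.0 min |

ochre run (percent of the starting material charged)

| time / s | ring / % |
|---|---|
| 15.0 | 19.2 |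
| 30.0 | 37.2 |
| 50.0 | 50.2 |
| 60.0 | 51.7 |
| 80.0 | 58.7 |
| 90.0 | 58.6 |

(standard deviation of a reading: 1 percentage point)



1. ranking by amount of ring, in percent of the starting material charged, from high to low, at 8.0 min (Friday's / Wednesday's / Monday's / Tuesday's / Sunday's)
2. the same order at 50 s (Friday's / Wednesday's / Monday's / Tuesday's / Sunday's)
3. the amount of ring, in percent of the starting material charged of the flask you put first, at 8.0 min
4. the amount of ring, in percent of the starting material charged of the flask you put last, at 8.0 min

**Ring clock.** Take the last reading as the plateau and the rise as first order. The reading at 30.0 s then gives h = 20.6 s: the ring half-time, the time in which ring closes half of its gap to the plateau. It is a reading and carries the scatter. By 90.0 s a small gap remains, so this reckoning puts the ochre plateau at 61.6%.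

**Monday's beside ochre.** Monday's looks like the same flask: 1.10 equiv against 1.1 equiv, and 0.50 M against 0.55 M. Its 8.0 min spans 23.3 ring half-times, so Monday's should stand at its plateau. Suppose ring waits on a slow closing while starting material catches what waits. At nearly equal equivalents this reckoning takes the loss as proportional to the charge, and Monday's is more dilute, which gives 65.1% ring. Under that supposition, starting material that goes quickly beside h leaves less to catch what waits. Tuesday's, at Monday's charge, carries 4.00 times the equivalents, so if uptake follows activator, this reckoning places Tuesday's above Monday's, with the margin left open.

**The forecast.** It gives Friday's > Tuesday's > Monday's > Sunday's > Wednesday's at 8.0 min and Tuesday's > Sunday's > Monday's > Wednesday's > Friday's at 50 s. Its first flask stands at 85% (72% to 91%) and its last at 39% (33% to 45%). It holds Monday's and Tuesday's near 62: “Tuesday edges Monday if any activator is depleted.” The reckoning above also puts Tuesday's higher, but it gives Monday's 65.1% and ties Tuesday's gain to the speed of uptake.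

**The flasks.** The order is Tuesday's > Sunday's > Friday's > Monday's > Wednesday's at 8.0 min and Tuesday's > Sunday's > Monday's > Wednesday's > Friday's at 50 s, with Wednesday's last at 58.8%.

    starting material + activated form → open dimer (k = 0.120 /M/s)
    activated form → ring (k = 0.0340 /s)
    starting material + activator → activated form (k = 0.570 /M/s)
    2 activator → self-condensation product (k = 0.0960 /M/s)

Monday's ends at 64.9%, and Tuesday's stands higher. In Tuesday's, activation alone, with the other concentrations as charged, gives starting material a half-life of 0.55 s, against the ring half-time of 20.6 s read from the ochre run, a ratio of 37.5. At 0.0376 min Tuesday's starting material still goes 12 times faster into activated form than into open dimer, and Tuesday's ends with 8.41% open dimer and 91.6% ring.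

The readings stem from a simulated flask for substances that don't exist; the scatter is artificial.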